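The data are simulated for substances that don't exist; scatter was added.

**Minutes of the meeting on the flask charged with 0.40 M of J**

The chair opened with the alpha run: J fell to 29.9% of its charge by 2.50 min, a decay with time constant 2.07 min, while theta, charged with 0.30 M, stood at 31.0% at that time.

| setting | alpha | theta | flask |
|---|---|---|---|
| J | 0.20 M | 0.30 M | 0.40 M |
| Z | 78 mM (held) | 78 mM (held) | 78 mM (held) |
| remark | run made earlier | run made earlier |  |
| time |  |  | 3.0 min |

- alpha (time / min: Q / %, L / %, J / %): 0.333: 2.0, 1.2, 85.8; 0.833: 6.0, 3.3, 67.9; 1.50: 9.6, 6.0, 48.9; 2.50: 11.9, 7.2, 29.9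
- theta (time / min: Q / %, L / %, J / %): 0.333: 2.3, 0.8, 84.7; 0.833: 6.3, 3.3, 67.6; 1.50: 8.9, 5.9, 49.1; 2.50: 11.9, 6.4, 31.0

(standard deviation of a reading: 0.5 percentage points)

* how much Q and L together there is at 3.0 min, in percent of the J charged
* the change that raises the amount of Q and L together at 3.0 min, in percent of the J charged most ("none" if none brings more than 2 percentage points) (Tuesday's / Sunday's / none)
* amount of Q and L together at 3.0 min, in percent of the J charged, after Sunday's

- Tuesday's: doubling the transfer coefficient of Z, all else as stated
- Sunday's: doubling the saturation concentration of Z, all else as stated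

I proposed following one molecule of J through its fork and asking where it ends. In the last alpha reading, 11.9% of the charge stood as Q with its L, against 70.1% of J spent, which gives 0.170. This is the kept share, the fraction standing as Q with its L per fraction of J spent, which the trade calls overall selectivity; it is a reading, each term carrying a scatter of 0.5 percentage points. Theta gave 0.172, about the same, so I carried the share to the flask's larger charge. With that time constant I reckoned 76.5% of J spent by 3.0 min, and my own estimate became 13.0%.

The forecaster differed, holding to 18.9%, and named Sunday's as the better change, with 25% after it. The stated ground ran: “so D is scarcely depleted and transfer isn't limiting”.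

The flask gave 12.1%. Sunday's proved the stronger change, worth 8.1 points against 5.3 points for Tuesday's, and it brought the flask to 20.2%.

    D ⇌ G (K = 150, k = 0.160 s⁻¹)
    J → X (k = 0.00630 s⁻¹)
    D + Q → E (k = 0.280 M⁻¹ s⁻¹)
    D + Q ⇌ L, settled at all times (K = 71.0 M⁻¹)
    Z ⇌ D, rate k5*(csat - [D]) (kL = 0.0580 s⁻¹)
    J + D → Q (k = 0.0890 M⁻¹ s⁻¹)

At 3.00 min in this flask, J is used by the step to X 3.3 times as fast as by the step to Q, where the forecast put the two at 0.285 and 0.185 per minute, so 0.233 of the J then reacting goes to Q. The flask's kept share to that time is 0.159 on 76.2% of J spent, and the same flask stopped at 50 s has spent 32.0% of its J, on which the share 0.170 gives 5.44%, while it holds 5.53%.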